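**Plan**

- Retrosynthesis: the O7 isopropyl ether is cleaved last. Ring A is cut at C4a–C5 (6π electrocyclisation) and unrolled to a 3-isopropoxy-4-methoxycyclobutenone hanging on a 2-aryl-4-pyranone. The C8–C8a bond is then cut (pyranonyl Grignard reagent plus isopropyl semisquarate), and the pyranone is cut at O1–C8a and C2–C3 (enolate of 4-methoxybut-3-en-2-one plus 3,4,5-trimethoxybenzoyl chloride).
- Forward: ring B is bought. Ring C is closed first as a monocyclic 2-aryl-4-pyranone and iodinated at the CH next to the ring oxygen. The four-membered ring is attached at that carbon, and ring A is formed last by thermal ring expansion of the cyclobutenone onto the pyranone C=C bond.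
- Enabling feature: ring A (C4a, C5, C6, C7, C8, C8a) is a benzene with oxygen on C5, C7 and C8 and hydrogen on C6. These four carbons map one to one onto the semisquarate ring (ketone carbon to C5–OH, CH to C6, isopropoxy carbon to C7, methoxylated carbinol carbon to C8), while C4a and C8a are the CH=C(O) unit of the pyranone.
- Stereochemistry: the target is achiral; the racemic centres formed on the way all end as sp2 carbons.

Key step: step 8

Remark: the three chiral intermediates of the route are racemic and are written without stereodescriptors; none of their stereocentres survives into the target.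

**Route**

Step 1
Reactants: 1 3,4,5-trimethoxybenzoyl chloride; 2 (E)-4-methoxybut-3-en-2-one
Product: 4 (E)-5-methoxy-1-(3,4,5-trimethoxyphenyl)pent-4-ene-1,3-dione, via lithium dienolate 3 (not isolated)
Conditions: LiN(SiMe3)2 (2.05 equiv), 2 (2.0 equiv), THF, −78 °C; then 1 (1.0 equiv), −78 °C; aq. NH4Cl
Reagents that add atoms: none
Why: Claisen-type C-acylation of the kinetic lithium enolate of the methyl ketone by the aroyl chloride, in which the second equivalent of enolate deprotonates the more acidic β-diketone as it forms and so holds back O-acylation and double acylation.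

Step 2
Reactants: 4 (E)-5-methoxy-1-(3,4,5-trimethoxyphenyl)pent-4-ene-1,3-dione
Product: 5 2-(3,4,5-trimethoxyphenyl)-4H-pyran-4-one
Conditions: TFA (0.5 equiv), CH2Cl2, rt
Reagents that add atoms: none
Why: acid-catalysed conjugate addition of the enol oxygen of the aryl ketone to the β-methoxy enone followed by loss of methanol (addition–elimination) should close the 4-pyranone, the standard cyclisation of 5-methoxypent-4-ene-1,3-diones.

Step 3
Reactants: 5 2-(3,4,5-trimethoxyphenyl)-4H-pyran-4-one
Product: 7 2-iodo-6-(3,4,5-trimethoxyphenyl)-4H-pyran-4-one, via pyranonylzinc chloride 6 (not isolated)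
Conditions: TMPZnCl·LiCl (TMP = 2,2,6,6-tetramethylpiperidide, 1.2 equiv), THF, 25 °C; then I2 (1.3 equiv), THF, 0 °C; aq. Na2S2O3
Reagents that add atoms: iodine, II
Why: directed C–H zincation with a hindered, magnesium-free zinc amide followed by iodolysis, in which, with no Lewis acid on the carbonyl oxygen, the base should remove the most acidic ring hydrogen (on the carbon next to the ring oxygen, as in the C2 zincation of chromones), and the covalent C–Zn bond neither triggers ring opening nor adds to a second pyranone before iodine fixes the position as the iodide.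

Step 4
Reactants: 8 diisopropyl squarate (3,4-diisopropoxycyclobut-3-ene-1,2-dione)
Product: 9 4-hydroxy-2,3-diisopropoxycyclobut-2-en-1-one (racemic)
Conditions: LiAlH(OtBu)3 (1.1 equiv), THF, −78 → 0 °C; H2O quench
Reagents that add atoms: none
Why: chemoselective 1,2-reduction of one of the two equivalent carbonyl groups by a bulky, mild aluminium hydride that should stop at the mono-carbinol; the new stereocentre is racemic and is destroyed in step 5.

Step 5
Reactants: 9 4-hydroxy-2,3-diisopropoxycyclobut-2-en-1-one
Product: 10 3-isopropoxycyclobut-3-ene-1,2-dione (isopropyl semisquarate)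
Conditions: conc. aq. HCl (cat.), CH2Cl2, rt
Reagents that add atoms: water, O
Why: acid-catalysed allylic transposition typical of squarate carbinols, in which ionisation of the carbinol gives an alkoxy-stabilised cyclobutenyl cation that takes up water at the alkoxy carbon next to the ketone and expels isopropanol, leaving the 1,2-dione with a single vinylogous ester.

Step 6
Reactants: 7 2-iodo-6-(3,4,5-trimethoxyphenyl)-4H-pyran-4-one; 10 3-isopropoxycyclobut-3-ene-1,2-dione
Product: 12 4-hydroxy-3-isopropoxy-4-[4-oxo-6-(3,4,5-trimethoxyphenyl)-4H-pyran-2-yl]cyclobut-2-en-1-one (racemic), via pyranonylmagnesium chloride 11 (not isolated)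
Conditions: iPrMgCl·LiCl (1.05 equiv), THF, −78 °C, 15 min; cannulated into 10 (1.3 equiv), THF, −78 °C; aq. NH4Cl at −78 °C
Reagents that add atoms: none
Why: iodine–magnesium exchange of the electron-poor alkenyl iodide with the turbo-Grignard reagent should be fast at −78 °C, where the pyranone carbonyl is inert, and the Grignard reagent should add 1,2 to the ketone carbonyl attached to the alkoxy-bearing carbon of the semisquarate (the other carbonyl is a deactivated vinylogous ester), as Grignard and organolithium reagents do with squarate esters; the carbinol stereocentre forms racemic and becomes an sp2 carbon in step 8.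

Step 7
Reactants: 12 4-hydroxy-3-isopropoxy-4-[4-oxo-6-(3,4,5-trimethoxyphenyl)-4H-pyran-2-yl]cyclobut-2-en-1-one
Product: 13 3-isopropoxy-4-methoxy-4-[4-oxo-6-(3,4,5-trimethoxyphenyl)-4H-pyran-2-yl]cyclobut-2-en-1-one (racemic)
Conditions: MeI (10 equiv), Ag2O (2 equiv), MeCN, rt, dark
Reagents that add atoms: iodomethane, CI
Why: Purdie O-methylation under nearly neutral conditions, the usual way to cap 4-hydroxycyclobutenones before thermolysis, should install the future C8 methoxy group without the strong base that would open the strained ketol and without alkylating the weakly nucleophilic pyranone oxygen.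

Step 8
Reactants: 13 3-isopropoxy-4-methoxy-4-[4-oxo-6-(3,4,5-trimethoxyphenyl)-4H-pyran-2-yl]cyclobut-2-en-1-one
Product: 16 5-hydroxy-7-isopropoxy-8-methoxy-2-(3,4,5-trimethoxyphenyl)-4H-chromen-4-one, via dienylketene 14 (not isolated), via bicyclic dienone 15 (not isolated)
Conditions: p-xylene (0.01 M, degassed), reflux (138 °C), Ar
Reagents that add atoms: none
Why: Heating should open the cyclobutenone by a conrotatory 4π electrocyclic cleavage of the bond between the ketone carbon and the methoxylated carbon to give dienylketene 14, whose 6π electrocyclisation bonds the ketene carbon to the pyranone CH next to the carbonyl (the new C4a–C5 bond) and gives dienone 15; enolisation of the doubly activated C4a–H then delivers the phenol, pulled on by aromatisation and by the hydrogen bond from the new 5-OH to the C4 carbonyl. The closest known reaction type is the Moore–Liebeskind benzannulation of 4-alkenyl- and 4-heteroaryl-4-alkoxycyclobutenones to phenols and hydroquinone monoethers, here with the enol-ether C=C bond of a 4-pyranone as the unsaturated arm. Ring A, the only ring closed, arises by a thermally allowed disrotatory 6π electrocyclisation of the hexatriene made up of the ketene C=C, the former cyclobutene C=C and the pyranone C=C bond, so it is formed already fused to ring C. No stereocentre results, since the carbinol carbon of 13 becomes C8 and the transient C4a centre of 15 is erased by the tautomerisation. The step needs torquoselectivity and regioselectivity: the methoxy donor on the breaking bond rotates outward, which turns the pyranonyl group inward toward the ketene, and closure can reach only one carbon because the other neighbour of the attachment carbon is the ring oxygen. High dilution under argon should keep the ketene from dimerising or being oxidised before it cyclises.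

Step 9
Reactants: 16 5-hydroxy-7-isopropoxy-8-methoxy-2-(3,4,5-trimethoxyphenyl)-4H-chromen-4-one
Product: 17 5,7-dihydroxy-8-methoxy-2-(3,4,5-trimethoxyphenyl)-4H-chromen-4-one (3',4',5'-trimethoxywogonin)
Conditions: BCl3 (3 equiv, 1 M in CH2Cl2), CH2Cl2, −78 → −10 °C; then H2O/THF, rt
Reagents that add atoms: none
Why: Lewis-acid dealkylation in which BCl3, after binding the 5-OH/C4=O pair, should cleave the secondary isopropyl–oxygen bond, which ionises far more readily than a methyl–oxygen bond, so that below −10 °C the methyl ethers (including the crowded 8- and 4'-methoxy groups, which BCl3 attacks only at room temperature) are expected to remain.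

**Compound list**

1 | 3,4,5-trimethoxybenzoyl chloride | COc1cc(C(=O)Cl)cc(OC)c1OC | starting material
2 | (E)-4-methoxybut-3-en-2-one | CO/C=C/C(C)=O | starting material
3 | lithium (E)-4-methoxybuta-1,3-dien-2-olate | CO/C=C/C(=C)[O-].[Li+] | intermediate
4 | (E)-5-methoxy-1-(3,4,5-trimethoxyphenyl)pent-4-ene-1,3-dione | CO/C=C/C(=O)CC(=O)c1cc(OC)c(OC)c(OC)c1 | intermediate
5 | 2-(3,4,5-trimethoxyphenyl)-4H-pyran-4-one | O=c1ccoc(-c2cc(OC)c(OC)c(OC)c2)c1 | intermediate
6 | chloro[4-oxo-6-(3,4,5-trimethoxyphenyl)-4H-pyran-2-yl]zinc, LiCl complex | O=c1cc([Zn]Cl)oc(-c2cc(OC)c(OC)c(OC)c2)c1.[Li+].[Cl-] | intermediate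
7 | 2-iodo-6-(3,4,5-trimethoxyphenyl)-4H-pyran-4-one | O=c1cc(I)oc(-c2cc(OC)c(OC)c(OC)c2)c1 | intermediate
8 | diisopropyl squarate (3,4-diisopropoxycyclobut-3-ene-1,2-dione) | CC(C)OC1=C(OC(C)C)C(=O)C1=O | starting material
9 | 4-hydroxy-2,3-diisopropoxycyclobut-2-en-1-one (racemic) | CC(C)OC1=C(OC(C)C)C(O)C1=O | intermediate
10 | 3-isopropoxycyclobut-3-ene-1,2-dione | CC(C)OC1=CC(=O)C1=O | intermediate
11 | chloro[4-oxo-6-(3,4,5-trimethoxyphenyl)-4H-pyran-2-yl]magnesium, LiCl complex | O=c1cc([Mg]Cl)oc(-c2cc(OC)c(OC)c(OC)c2)c1.[Li+].[Cl-] | intermediate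
12 | 4-hydroxy-3-isopropoxy-4-[4-oxo-6-(3,4,5-trimethoxyphenyl)-4H-pyran-2-yl]cyclobut-2-en-1-one (racemic) | CC(C)OC1=CC(=O)C1(O)c1cc(=O)cc(-c2cc(OC)c(OC)c(OC)c2)o1 | intermediate
13 | 3-isopropoxy-4-methoxy-4-[4-oxo-6-(3,4,5-trimethoxyphenyl)-4H-pyran-2-yl]cyclobut-2-en-1-one (racemic) | COC1(c2cc(=O)cc(-c3cc(OC)c(OC)c(OC)c3)o2)C(OC(C)C)=CC1=O | intermediate
14 | (3Z)-3-isopropoxy-4-methoxy-4-[4-oxo-6-(3,4,5-trimethoxyphenyl)-4H-pyran-2-yl]buta-1,3-dien-1-one | O=C=C/C(OC(C)C)=C(/OC)c1cc(=O)cc(-c2cc(OC)c(OC)c(OC)c2)o1 | intermediate
15 | 7-isopropoxy-8-methoxy-2-(3,4,5-trimethoxyphenyl)-4aH-chromene-4,5-dione (racemic) | O=C1C=C(OC(C)C)C(OC)=C2OC(c3cc(OC)c(OC)c(OC)c3)=CC(=O)C12 | intermediate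
16 | 5-hydroxy-7-isopropoxy-8-methoxy-2-(3,4,5-trimethoxyphenyl)-4H-chromen-4-one | COc1cc(-c2cc(=O)c3c(O)cc(OC(C)C)c(OC)c3o2)cc(OC)c1OC | intermediate
17 | 5,7-dihydroxy-8-methoxy-2-(3,4,5-trimethoxyphenyl)-4H-chromen-4-one (3',4',5'-trimethoxywogonin) | COc1cc(-c2cc(=O)c3c(O)cc(O)c(OC)c3o2)cc(OC)c1OC | target

**Step count and risks**

Total: 9 steps. Longest linear sequence: 7 steps (steps 1, 2, 3, 6, 7, 8, 9); steps 4 and 5 make the semisquarate in a side branch.

Most likely to fail, first: step 6. The exchange reagent may add to the iodopyranone by conjugate addition–elimination instead of exchanging, or the magnesiated pyranone may condense with unreacted iodide before it meets the semisquarate. The fallback avoids any free Grignard reagent. It sets out from pyranone 5, which is zincated with TMPZnCl·LiCl exactly as in step 3 to give zinc reagent 6, but the iodine quench is left out. Instead MgCl2 (1 equiv in THF) and semisquarate 10 are added at −20 °C and the mixture is warmed to rt. The zinc reagent is stable toward the pyranone, and MgCl2 activation is known to make arylzinc halides add to carbonyl groups. The route is rejoined at carbinol 12, and no compound outside the list arises (F0).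

Second: step 8. The 6π closure onto the electron-poor pyranone double bond may be too slow, so that the ketene is lost by dimerisation or by capture of adventitious nucleophiles, or the ring opening may partly turn the pyranonyl group outward. The fallback gives up the squarate disconnection for classical flavone chemistry and also avoids the BCl3 step.

- It sets out from acid chloride 1. Purchased 1-(2,4,6-trihydroxyphenyl)ethanone is converted to its lithium polyanion with LiN(SiMe3)2 (THF, −78 °C) and acylated with 1 to give 1-(2,4,6-trihydroxyphenyl)-3-(3,4,5-trimethoxyphenyl)propane-1,3-dione F1.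
- Cyclodehydration (H2SO4 in AcOH, 95 °C) should give 5,7-dihydroxy-2-(3,4,5-trimethoxyphenyl)-4H-chromen-4-one F2.
- The non-chelated 7-OH is benzylated (benzyl bromide, K2CO3, acetone) to 7-(benzyloxy)-5-hydroxy-2-(3,4,5-trimethoxyphenyl)-4H-chromen-4-one F3.
- Elbs persulfate oxidation (K2S2O8, aq. KOH/pyridine, rt) places oxygen para to the 5-OH as potassium 7-(benzyloxy)-5-hydroxy-4-oxo-2-(3,4,5-trimethoxyphenyl)-4H-chromen-8-yl sulfate F4.
- Acid hydrolysis (aq. HCl, Na2SO3, warm) gives 7-(benzyloxy)-5,8-dihydroxy-2-(3,4,5-trimethoxyphenyl)-4H-chromen-4-one F5.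
- Dimethyl sulfate (1 equiv) and K2CO3 in acetone methylate only the free 8-OH, since the 5-OH is held by the carbonyl, to give 7-(benzyloxy)-5-hydroxy-8-methoxy-2-(3,4,5-trimethoxyphenyl)-4H-chromen-4-one F6.
- Hydrogenolysis (H2, Pd/C, EtOAc) rejoins the route at the target 17.

Third: step 7. Methylation of the crowded tertiary carbinol may stall, or the basic Ag2O may open the strained ketol by retro-addition or ring contraction. The fallback leaves the methylation out and sets out from carbinol 12. It is heated as such in degassed toluene at 110 °C under argon; the free hydroxyl also rotates outward, and the same ring expansion should give the hydroquinone 5,8-dihydroxy-7-isopropoxy-2-(3,4,5-trimethoxyphenyl)-4H-chromen-4-one F7. Any quinone formed by air is reduced back with aq. Na2S2O4 during work-up. Dimethyl sulfate (1 equiv) and K2CO3 in acetone then methylate the 8-OH, the only phenol not chelated to the carbonyl, and the route is rejoined at 16.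

Further compounds
F0 | step 6 | none | none
F1 | step 8 | 1-(2,4,6-trihydroxyphenyl)-3-(3,4,5-trimethoxyphenyl)propane-1,3-dione | COc1cc(C(=O)CC(=O)c2c(O)cc(O)cc2O)cc(OC)c1OC
F2 | step 8 | 5,7-dihydroxy-2-(3,4,5-trimethoxyphenyl)-4H-chromen-4-one | COc1cc(-c2cc(=O)c3c(O)cc(O)cc3o2)cc(OC)c1OC
F3 | step 8 | 7-(benzyloxy)-5-hydroxy-2-(3,4,5-trimethoxyphenyl)-4H-chromen-4-one | COc1cc(-c2cc(=O)c3c(O)cc(OCc4ccccc4)cc3o2)cc(OC)c1OC
F4 | step 8 | potassium 7-(benzyloxy)-5-hydroxy-4-oxo-2-(3,4,5-trimethoxyphenyl)-4H-chromen-8-yl sulfate | COc1cc(-c2cc(=O)c3c(O)cc(OCc4ccccc4)c(OS(=O)(=O)[O-])c3o2)cc(OC)c1OC.[K+]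
F5 | step 8 | 7-(benzyloxy)-5,8-dihydroxy-2-(3,4,5-trimethoxyphenyl)-4H-chromen-4-one | COc1cc(-c2cc(=O)c3c(O)cc(OCc4ccccc4)c(O)c3o2)cc(OC)c1OC
F6 | step 8 | 7-(benzyloxy)-5-hydroxy-8-methoxy-2-(3,4,5-trimethoxyphenyl)-4H-chromen-4-one | COc1cc(-c2cc(=O)c3c(O)cc(OCc4ccccc4)c(OC)c3o2)cc(OC)c1OC
F7 | step 7 | 5,8-dihydroxy-7-isopropoxy-2-(3,4,5-trimethoxyphenyl)-4H-chromen-4-one | COc1cc(-c2cc(=O)c3c(O)cc(OC(C)C)c(O)c3o2)cc(OC)c1OC
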